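**Retrosynthetic overview**

1. Target 31 ← hydrogenolysis of the two benzylic C–O groups of (1S)-depsidone 30 ← acid equilibration and separation of the acetal epimers 29 ← seven-membered depsidone lactone (ring A acid onto the C-5 phenol of ring B) ← diaryl ether by SNAr of the ring B C-4 phenoxide on fluoroarene 24.
2. Ring B phthalide 16 ← C7a–C1 bond: an aryllithium at C7a closes the lactone onto a phenyl carbonate carried by the oxygen of the acetal carbon C3 (Parham-type 1,4 O→C acyl transfer).
3. Enabling feature: in the phthalide ring the carbonyl carbon C1 and the lactol carbon C3 are joined through O2, so C1 can ride as a carbonate on the C3 oxygen; C7a is the ring B carbon ortho to the C7 oxygen and para to the C5 oxygen, the site that bromination of a 2,3,5-trioxygenated benzaldehyde selects.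
4. The lactol centre is held as an acetal of (S)-1-phenylethanol from step 8 to the last step; both epimers are carried as far as depsidone 29, because the C-4 phenoxide of step 14 can open the acetal reversibly, and are equilibrated and separated in step 17.
5. Ring order: lactone ring of ring B (step 9), then the diaryl ether (step 14), then the seven-membered lactone (step 16).

Key step: step 9

Assumption: a 3-hydroxyphthalide lactol epimerises through its open 2-formylbenzoic acid form once acid or base is present, so the (S) centre is carried as an O-(1-phenylethyl) acetal, fixed by equilibration and separation at the last protected stage (step 17, the configuration of the separated epimer to be assigned by X-ray or NOE analysis) and freed only in the last, neutral step; the product should then be kept cold, neutral and aprotic.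

Compounds 1, 10 and 17 are commercial.

**Ring B**

Step 1
Reactants: 1 4-(benzyloxy)-2-hydroxybenzaldehyde
Product: 2 2-(allyloxy)-4-(benzyloxy)benzaldehyde
Conditions: allyl bromide, K2CO3, DMF, 25 °C
Reagents that add atoms: allyl bromide C=CCBr
Why: Williamson O-alkylation of the only phenol should give the allyl ether that later is the removable group on the ring B oxygen destined for the ester.

Step 2
Reactants: 2 2-(allyloxy)-4-(benzyloxy)benzaldehyde
Product: 4 2-(allyloxy)-4-(benzyloxy)phenol, via aryl formate 3 (not isolated)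
Conditions: 30% H2O2, H2SO4 (cat.), MeOH, 25 °C
Reagents that add atoms: hydrogen peroxide OO
Why: Acid-catalysed Dakin oxidation (Baeyer–Villiger-type aryl migration) of the electron-rich 2,4-dialkoxybenzaldehyde, then methanolysis of the formate, should replace CHO by OH without epoxidising the allyl group.

Step 3
Reactants: 4 2-(allyloxy)-4-(benzyloxy)phenol
Product: 6 3-(allyloxy)-5-(benzyloxy)-2-hydroxybenzaldehyde, via benzylic alcohol 5 (not isolated)
Conditions: MgCl2, Et3N, (CH2O)n, MeCN, reflux; then 1 M HCl
Reagents that add atoms: formaldehyde (from paraformaldehyde) C=O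
Why: Casnati–Skattebøl ortho-formylation, in which the magnesium phenoxide delivers formaldehyde to the single free ortho carbon and a second formaldehyde oxidises the benzylic alkoxide by hydride transfer.

Step 4
Reactants: 6 3-(allyloxy)-5-(benzyloxy)-2-hydroxybenzaldehyde
Product: 7 3-(allyloxy)-5-(benzyloxy)-2-[(triisopropylsilyl)oxy]benzaldehyde
Conditions: i-Pr3SiCl, imidazole, DMF, 40 °C
Reagents that add atoms: chlorotriisopropylsilane CC(C)[Si](Cl)(C(C)C)C(C)C
Why: Silylation of the phenol should give a bulky ether that survives the organometallic steps and later serves as the latent nucleophile for the diaryl ether.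

Step 5
Reactants: 7 3-(allyloxy)-5-(benzyloxy)-2-[(triisopropylsilyl)oxy]benzaldehyde
Product: 8 3-(allyloxy)-5-(benzyloxy)-6-bromo-2-[(triisopropylsilyl)oxy]benzaldehyde
Conditions: N-bromosuccinimide, MeCN, 0 → 25 °C
Reagents that add atoms: N-bromosuccinimide O=C1CCC(=O)N1Br
Why: Electrophilic aromatic bromination should go to the carbon ortho to the benzyloxy and para to the allyloxy group, as 3,5-dialkoxybenzaldehydes are brominated next to the formyl group and not between the two ethers.

Step 6
Reactants: 8 3-(allyloxy)-5-(benzyloxy)-6-bromo-2-[(triisopropylsilyl)oxy]benzaldehyde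
Product: 9 3-(allyloxy)-5-(benzyloxy)-6-bromo-2-[(triisopropylsilyl)oxy]benzoic acid
Conditions: NaClO2, NaH2PO4, 2-methyl-2-butene, t-BuOH/H2O, 25 °C
Reagents that add atoms: sodium chlorite [Na+].[O-]Cl=O
Why: Pinnick oxidation should convert the hindered aldehyde into the acid under buffered conditions while the alkene scavenger keeps hypochlorous acid away from the allyl ether.

Step 7
Reactants: 9 3-(allyloxy)-5-(benzyloxy)-6-bromo-2-[(triisopropylsilyl)oxy]benzoic acid; 10 (S)-1-phenylethanol
Product: 12 (S)-1-phenylethyl 3-(allyloxy)-5-(benzyloxy)-6-bromo-2-[(triisopropylsilyl)oxy]benzoate, via acid chloride 11 (not isolated)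
Conditions: 1-chloro-N,N,2-trimethylprop-1-en-1-amine, CH2Cl2, 0 → 25 °C; then 10, pyridine, DMAP (cat.), 25 °C
Reagents that add atoms: none
Why: Acylation of the alcohol by the acid chloride made under neutral conditions (nucleophilic catalysis by DMAP) should give the hindered ester with the carbinol configuration retained, since no bond to that carbon is broken.

Step 8
Reactants: 12 (S)-1-phenylethyl 3-(allyloxy)-5-(benzyloxy)-6-bromo-2-[(triisopropylsilyl)oxy]benzoate
Product: 14 {3-(allyloxy)-5-(benzyloxy)-6-bromo-2-[(triisopropylsilyl)oxy]phenyl}[(1S)-1-phenylethoxy]methyl phenyl carbonate (both epimers at the acetal carbon), via diisobutylaluminium hemiacetal 13 (not isolated)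
Conditions: i-Bu2AlH, CH2Cl2, −78 °C; then pyridine, DMAP, phenyl chloroformate, −78 → −20 °C; filtration through Et3N-deactivated silica, used at once
Reagents that add atoms: phenyl chloroformate O=C(Cl)Oc1ccccc1
Why: Reductive acylation of an ester, in which the tetrahedral aluminium hemiacetal is stable at −78 °C and is O-acylated in situ (here by a chloroformate) to the mixed acetal carbonate; the new acetal centre forms without control and both epimers are carried on.

Step 9
Reactants: 14 {3-(allyloxy)-5-(benzyloxy)-6-bromo-2-[(triisopropylsilyl)oxy]phenyl}[(1S)-1-phenylethoxy]methyl phenyl carbonate (both epimers at the acetal carbon)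
Product: 16 5-(allyloxy)-7-(benzyloxy)-3-[(1S)-1-phenylethoxy]-4-[(triisopropylsilyl)oxy]isobenzofuran-1(3H)-one (both epimers at C-3), via aryllithium 15 (not isolated)
Conditions: t-BuLi (2 equiv), THF/Et2O, −100 → −78 °C; then cold H2O
Reagents that add atoms: none
Why: Bromine–lithium exchange at −100 °C should outrun addition of t-BuLi to the carbonate and give aryllithium 15, whose carbanion attacks the carbonate carbonyl held on the acetal oxygen; the tetrahedral alkoxide then expels phenoxide, the best leaving group on that carbon, to leave the lactone (should the ring oxygen leave instead, the lithium hemiacetalate can re-add to the phenyl ester and give the same lactone). The closest known reaction is the Parham cyclisation of 2-bromobenzyl carbamates and carbonates to phthalides (anionic homo-Fries 1,4 O→C acyl transfer). The five-membered lactone closes in a 5-exo-trig mode on the C=O group. No stereocentre is made and the acetal carbon is not touched, so each epimer of 14 gives one epimer of 16, and the mixture is carried on as stable pseudo-esters until the epimers are equilibrated and separated in step 17. The step needs chemoselectivity (exchange before carbonyl addition, secured by the temperature and by the bulk of t-BuLi), and the site is fixed by the bromine placed in step 5. In one operation it should deliver the C–C bond, the lactone carbonyl at its final oxidation level and the protected lactol of ring B from an open-chain benzylic acetal.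

**Ring A**

Step 10
Reactants: 17 1-fluoro-3-methoxy-5-methylbenzene
Product: 18 2-bromo-1-fluoro-5-methoxy-3-methylbenzene
Conditions: N-bromosuccinimide, MeCN, 25 °C
Reagents that add atoms: N-bromosuccinimide O=C1CCC(=O)N1Br
Why: Electrophilic bromination of the anisole should go para to the methoxy group, which puts bromine on the carbon between methyl and fluorine that will carry the ester.

Step 11
Reactants: 18 2-bromo-1-fluoro-5-methoxy-3-methylbenzene
Product: 20 3-bromo-2-fluoro-6-methoxy-4-methylbenzaldehyde, via aryllithium 19 (not isolated)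
Conditions: LiN(i-Pr)2, THF, −78 °C; then DMF; then H2O
Reagents that add atoms: N,N-dimethylformamide CN(C)C=O
Why: Directed ortho-metalation by the lithium amide should take the most acidic proton, the one flanked by fluorine and methoxy, without touching the C–Br bond, and DMF formylates the aryllithium.

Step 12
Reactants: 20 3-bromo-2-fluoro-6-methoxy-4-methylbenzaldehyde
Product: 21 3-bromo-2-fluoro-6-methoxy-4-methylbenzaldehyde dimethyl acetal
Conditions: HC(OMe)3, TsOH (cat.), MeOH, 50 °C
Reagents that add atoms: trimethyl orthoformate COC(OC)OC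
Why: Acid-catalysed acetalisation with the orthoformate as water scavenger masks the aldehyde against the organolithium of the next step.

Step 13
Reactants: 21 3-bromo-2-fluoro-6-methoxy-4-methylbenzaldehyde dimethyl acetal
Product: 24 allyl 2-fluoro-3-formyl-4-methoxy-6-methylbenzoate, via aryllithium 22 (not isolated), via acetal ester 23 (not isolated)
Conditions: n-BuLi, THF, −78 °C; then added to allyl chloroformate, −78 °C; then 1 M HCl, THF, 25 °C
Reagents that add atoms: allyl chloroformate C=CCOC(=O)Cl; water O
Why: Bromine–lithium exchange at −78 °C gives an ortho-fluoro aryllithium that should be acylated by the chloroformate before it can lose LiF, and aqueous acid then hydrolyses the acetal.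

**Union and end game**

Step 14
Reactants: 16 5-(allyloxy)-7-(benzyloxy)-3-[(1S)-1-phenylethoxy]-4-[(triisopropylsilyl)oxy]isobenzofuran-1(3H)-one (both epimers at C-3); 24 allyl 2-fluoro-3-formyl-4-methoxy-6-methylbenzoate
Product: 26 allyl 2-{[5-(allyloxy)-7-(benzyloxy)-1-oxo-3-[(1S)-1-phenylethoxy]-1,3-dihydroisobenzofuran-4-yl]oxy}-3-formyl-4-methoxy-6-methylbenzoate (both epimers at C-3), via caesium phenoxide 25 (not isolated)
Conditions: CsF (0.2 equiv), DMF, 25 → 40 °C
Reagents that add atoms: none
Why: Fluoride cleaves the aryl silyl ether and the phenoxide displaces the fluoride of 24, activated by the ortho formyl and ortho ester groups (SNAr through a Meisenheimer adduct), the released fluoride carrying the chain; reversible loss of the lactone carboxylate from the acetal carbon ortho to the phenoxide (ortho-quinone methide) can only interconvert the two epimers, which are carried together at this stage.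

Step 15
Reactants: 26 allyl 2-{[5-(allyloxy)-7-(benzyloxy)-1-oxo-3-[(1S)-1-phenylethoxy]-1,3-dihydroisobenzofuran-4-yl]oxy}-3-formyl-4-methoxy-6-methylbenzoate (both epimers at C-3)
Product: 27 2-{[7-(benzyloxy)-5-hydroxy-1-oxo-3-[(1S)-1-phenylethoxy]-1,3-dihydroisobenzofuran-4-yl]oxy}-3-formyl-4-methoxy-6-methylbenzoic acid (both epimers at C-3)
Conditions: Pd(PPh3)4 (5 mol%), 4-methylbenzenesulfinic acid (2.5 equiv), CH2Cl2, 25 °C
Reagents that add atoms: none
Why: Zerovalent palladium ionises the allyl ester and the allyl aryl ether to π-allyl complexes that the sulfinate traps as the sulfone (Tsuji–Trost deallylation), which should free acid and phenol while the benzyl ether and the acetal linkage stay intact.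

Step 16
Reactants: 27 2-{[7-(benzyloxy)-5-hydroxy-1-oxo-3-[(1S)-1-phenylethoxy]-1,3-dihydroisobenzofuran-4-yl]oxy}-3-formyl-4-methoxy-6-methylbenzoic acid (both epimers at C-3)
Product: 29 4-(benzyloxy)-1,3-dihydro-10-methoxy-8-methyl-3,7-dioxo-1-[(1S)-1-phenylethoxy]-7H-isobenzofuro[4,5-b][1,4]benzodioxepin-11-carboxaldehyde (both epimers at C-1), via O-acylisourea 28 (not isolated)
Conditions: DCC, DMAP (cat.), CH2Cl2 (0.01 M), 0 → 25 °C
Reagents that add atoms: none
Why: Carbodiimide activation with acyl transfer through DMAP (Steglich esterification) should close the seven-membered lactone because the diaryl ether holds the acid next to the only free phenol.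

Step 17
Reactants: 29 4-(benzyloxy)-1,3-dihydro-10-methoxy-8-methyl-3,7-dioxo-1-[(1S)-1-phenylethoxy]-7H-isobenzofuro[4,5-b][1,4]benzodioxepin-11-carboxaldehyde (both epimers at C-1)
Product: 30 (1S)-4-(benzyloxy)-1,3-dihydro-10-methoxy-8-methyl-3,7-dioxo-1-[(1S)-1-phenylethoxy]-7H-isobenzofuro[4,5-b][1,4]benzodioxepin-11-carboxaldehyde
Conditions: camphorsulfonic acid (5 mol%), toluene, 4 Å molecular sieves, 25 °C, until the epimer composition is constant; Et3N; chromatography on silica; the remaining fraction of 29 is returned to the same conditions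
Reagents that add atoms: none
Why: Acid-catalysed epimerisation of a 3-alkoxyphthalide pseudo-ester, in which protonation of the lactone carbonyl lets the ring C–O bond at the acetal carbon open reversibly to an aryl(alkoxy)carbenium ion that the carboxyl group recloses from either face, should interconvert the two epimers, which are diastereomers because of the (S)-1-phenylethyl group and can be separated on silica; the (1S) configuration is thus set by separation and recycling, not by induction.

Step 18
Reactants: 30 (1S)-4-(benzyloxy)-1,3-dihydro-10-methoxy-8-methyl-3,7-dioxo-1-[(1S)-1-phenylethoxy]-7H-isobenzofuro[4,5-b][1,4]benzodioxepin-11-carboxaldehyde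
Product: 31 (1S)-1,3-dihydro-1,4-dihydroxy-10-methoxy-8-methyl-3,7-dioxo-7H-isobenzofuro[4,5-b][1,4]benzodioxepin-11-carboxaldehyde (the target)
Conditions: H2 (1 atm), 10% Pd/C, EtOAc, 20 °C; filtration and evaporation below 20 °C
Reagents that add atoms: none
Why: Hydrogenolysis breaks the O–CH2Ph and O–CH(CH3)Ph bonds and none of the bonds to the lactol carbon, so phenol and lactol should appear with the (S) configuration retained under neutral conditions.

**Compound list**

1 | 4-(benzyloxy)-2-hydroxybenzaldehyde | O=Cc1ccc(OCc2ccccc2)cc1O | starting material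
2 | 2-(allyloxy)-4-(benzyloxy)benzaldehyde | O=Cc1ccc(OCc2ccccc2)cc1OCC=C | intermediate
3 | 2-(allyloxy)-4-(benzyloxy)phenyl formate | O=COc1ccc(OCc2ccccc2)cc1OCC=C | intermediate
4 | 2-(allyloxy)-4-(benzyloxy)phenol | Oc1ccc(OCc2ccccc2)cc1OCC=C | intermediate
5 | 2-(allyloxy)-4-(benzyloxy)-6-(hydroxymethyl)phenol | OCc1cc(OCc2ccccc2)cc(OCC=C)c1O | intermediate
6 | 3-(allyloxy)-5-(benzyloxy)-2-hydroxybenzaldehyde | O=Cc1cc(OCc2ccccc2)cc(OCC=C)c1O | intermediate
7 | 3-(allyloxy)-5-(benzyloxy)-2-[(triisopropylsilyl)oxy]benzaldehyde | O=Cc1cc(OCc2ccccc2)cc(OCC=C)c1O[Si](C(C)C)(C(C)C)C(C)C | intermediate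
8 | 3-(allyloxy)-5-(benzyloxy)-6-bromo-2-[(triisopropylsilyl)oxy]benzaldehyde | O=Cc1c(Br)c(OCc2ccccc2)cc(OCC=C)c1O[Si](C(C)C)(C(C)C)C(C)C | intermediate
9 | 3-(allyloxy)-5-(benzyloxy)-6-bromo-2-[(triisopropylsilyl)oxy]benzoic acid | OC(=O)c1c(Br)c(OCc2ccccc2)cc(OCC=C)c1O[Si](C(C)C)(C(C)C)C(C)C | intermediate
10 | (S)-1-phenylethanol | C[C@H](O)c1ccccc1 | starting material
11 | 3-(allyloxy)-5-(benzyloxy)-6-bromo-2-[(triisopropylsilyl)oxy]benzoyl chloride | ClC(=O)c1c(Br)c(OCc2ccccc2)cc(OCC=C)c1O[Si](C(C)C)(C(C)C)C(C)C | intermediate
12 | (S)-1-phenylethyl 3-(allyloxy)-5-(benzyloxy)-6-bromo-2-[(triisopropylsilyl)oxy]benzoate | C[C@H](OC(=O)c1c(Br)c(OCc2ccccc2)cc(OCC=C)c1O[Si](C(C)C)(C(C)C)C(C)C)c1ccccc1 | intermediate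
13 | diisobutylaluminium hemiacetal of 12 (both epimers) | C[C@H](OC(O[Al](CC(C)C)CC(C)C)c1c(Br)c(OCc2ccccc2)cc(OCC=C)c1O[Si](C(C)C)(C(C)C)C(C)C)c1ccccc1 | intermediate
14 | {3-(allyloxy)-5-(benzyloxy)-6-bromo-2-[(triisopropylsilyl)oxy]phenyl}[(1S)-1-phenylethoxy]methyl phenyl carbonate (both epimers at the acetal carbon) | C[C@H](OC(OC(=O)Oc1ccccc1)c1c(Br)c(OCc2ccccc2)cc(OCC=C)c1O[Si](C(C)C)(C(C)C)C(C)C)c1ccccc1 | intermediate
15 | aryllithium from 14 (lithium in place of bromine) | C[C@H](OC(OC(=O)Oc1ccccc1)c1c([Li])c(OCc2ccccc2)cc(OCC=C)c1O[Si](C(C)C)(C(C)C)C(C)C)c1ccccc1 | intermediate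
16 | 5-(allyloxy)-7-(benzyloxy)-3-[(1S)-1-phenylethoxy]-4-[(triisopropylsilyl)oxy]isobenzofuran-1(3H)-one (both epimers at C-3) | CC(C)[Si](Oc1c(OCC=C)cc(OCc2ccccc2)c3c1C(O[C@@H](C)c4ccccc4)OC3=O)(C(C)C)C(C)C | intermediate
17 | 1-fluoro-3-methoxy-5-methylbenzene | COc1cc(C)cc(F)c1 | starting material
18 | 2-bromo-1-fluoro-5-methoxy-3-methylbenzene | COc1cc(C)c(Br)c(F)c1 | intermediate
19 | (3-bromo-2-fluoro-6-methoxy-4-methylphenyl)lithium | COc1cc(C)c(Br)c(F)c1[Li] | intermediate
20 | 3-bromo-2-fluoro-6-methoxy-4-methylbenzaldehyde | COc1cc(C)c(Br)c(F)c1C=O | intermediate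
21 | 3-bromo-2-fluoro-6-methoxy-4-methylbenzaldehyde dimethyl acetal | COc1cc(C)c(Br)c(F)c1C(OC)OC | intermediate
22 | [3-(dimethoxymethyl)-2-fluoro-4-methoxy-6-methylphenyl]lithium | COc1cc(C)c([Li])c(F)c1C(OC)OC | intermediate
23 | allyl 3-(dimethoxymethyl)-2-fluoro-4-methoxy-6-methylbenzoate | COc1cc(C)c(C(=O)OCC=C)c(F)c1C(OC)OC | intermediate
24 | allyl 2-fluoro-3-formyl-4-methoxy-6-methylbenzoate | COc1cc(C)c(C(=O)OCC=C)c(F)c1C=O | intermediate
25 | caesium 5-(allyloxy)-7-(benzyloxy)-1-oxo-3-[(1S)-1-phenylethoxy]-1,3-dihydroisobenzofuran-4-olate (both epimers at C-3) | [Cs+].[O-]c1c(OCC=C)cc(OCc2ccccc2)c3c1C(O[C@@H](C)c4ccccc4)OC3=O | intermediate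
26 | allyl 2-{[5-(allyloxy)-7-(benzyloxy)-1-oxo-3-[(1S)-1-phenylethoxy]-1,3-dihydroisobenzofuran-4-yl]oxy}-3-formyl-4-methoxy-6-methylbenzoate (both epimers at C-3) | COc1cc(C)c(C(=O)OCC=C)c(c1C=O)Oc1c(OCC=C)cc(OCc2ccccc2)c3c1C(O[C@@H](C)c4ccccc4)OC3=O | intermediate
27 | 2-{[7-(benzyloxy)-5-hydroxy-1-oxo-3-[(1S)-1-phenylethoxy]-1,3-dihydroisobenzofuran-4-yl]oxy}-3-formyl-4-methoxy-6-methylbenzoic acid (both epimers at C-3) | COc1cc(C)c(C(O)=O)c(c1C=O)Oc1c(O)cc(OCc2ccccc2)c3c1C(O[C@@H](C)c4ccccc4)OC3=O | intermediate
28 | O-acylisourea of 27 (acid activated by DCC, both epimers at C-3) | COc1cc(C)c(C(=O)OC(=NC2CCCCC2)NC2CCCCC2)c(c1C=O)Oc1c(O)cc(OCc2ccccc2)c3c1C(O[C@@H](C)c4ccccc4)OC3=O | intermediate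
29 | 4-(benzyloxy)-1,3-dihydro-10-methoxy-8-methyl-3,7-dioxo-1-[(1S)-1-phenylethoxy]-7H-isobenzofuro[4,5-b][1,4]benzodioxepin-11-carboxaldehyde (both epimers at C-1) | COc1cc(C)c2c(c1C=O)Oc1c(cc(OCc3ccccc3)c3c1C(O[C@@H](C)c4ccccc4)OC3=O)OC2=O | intermediate
30 | (1S)-4-(benzyloxy)-1,3-dihydro-10-methoxy-8-methyl-3,7-dioxo-1-[(1S)-1-phenylethoxy]-7H-isobenzofuro[4,5-b][1,4]benzodioxepin-11-carboxaldehyde | COc1cc(C)c2c(c1C=O)Oc1c(cc(OCc3ccccc3)c3c1[C@@H](O[C@@H](C)c4ccccc4)OC3=O)OC2=O | intermediate
31 | (1S)-1,3-dihydro-1,4-dihydroxy-10-methoxy-8-methyl-3,7-dioxo-7H-isobenzofuro[4,5-b][1,4]benzodioxepin-11-carboxaldehyde | COc1cc(C)c2c(c1C=O)Oc1c(cc(O)c3c1[C@@H](O)OC3=O)OC2=O | target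

**Count and risks**

Total step count: 18. Longest linear sequence: 14 steps (steps 1–9, then 14–18).

Steps most likely to fail:

1. Step 8. The aluminium hemiacetal may collapse to the aldehyde (or be reduced further) before it is acylated, and the acetal carbonate may ionise during isolation. Fallback: set out from aldehyde 8 and add phenyl chloroformate across the C=O group (pyridine cat., CH2Cl2) to give the α-chloro carbonate F1. Then replace chloride by alcohol 10 with AgOSO2CF3 and 2,6-di-tert-butylpyridine at −40 °C (Koenigs–Knorr-type substitution). This comes back to the route at 14 and builds the tether from the aldehyde level instead of by reduction of the ester.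

2. Step 9. t-BuLi may add to the carbonate in competition with the exchange, the aryllithium may be quenched by proton transfer from the neighbouring benzyloxy methylene group, or the tetrahedral intermediate may open with loss of the alkoxy group. Fallback: set out from aldehyde 8 and mask it as the dimethyl acetal F2 (HC(OMe)3, TsOH). Carry out bromine–lithium exchange with n-BuLi at −78 °C, carboxylate with CO2 and hydrolyse with aqueous HCl to the racemic hydroxyphthalide F3 (ring–chain closure of the formyl acid). Form the pseudo-ester with alcohol 10 (camphorsulfonic acid, toluene, 4 Å molecular sieves) and come back to the route at 16. Here the C7a–C1 bond is made by intermolecular carboxylation and the ring is closed at oxygen.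

3. Step 18. The aryl aldehyde may be over-reduced, the benzylic acetal C–O bond at the lactol carbon may be hydrogenolysed, and the freed lactol may epimerise. Fallback: set out from 30 and remove both benzylic groups by Lewis-acid dealkylation with a cation scavenger (BCl3, pentamethylbenzene, CH2Cl2, −78 °C, pH 7 buffer quench). This cleaves the O–benzyl and O–(1-phenylethyl) bonds through the benzylic cations and comes back at 31; it makes no new compound (F0).

Further compounds
F1 | step 8 | {3-(allyloxy)-5-(benzyloxy)-6-bromo-2-[(triisopropylsilyl)oxy]phenyl}(chloro)methyl phenyl carbonate | ClC(OC(=O)Oc1ccccc1)c1c(Br)c(OCc2ccccc2)cc(OCC=C)c1O[Si](C(C)C)(C(C)C)C(C)C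
F2 | step 9 | 3-(allyloxy)-5-(benzyloxy)-6-bromo-2-[(triisopropylsilyl)oxy]benzaldehyde dimethyl acetal | COC(OC)c1c(Br)c(OCc2ccccc2)cc(OCC=C)c1O[Si](C(C)C)(C(C)C)C(C)C
F3 | step 9 | 5-(allyloxy)-7-(benzyloxy)-3-hydroxy-4-[(triisopropylsilyl)oxy]isobenzofuran-1(3H)-one (racemic) | CC(C)[Si](Oc1c(OCC=C)cc(OCc2ccccc2)c3c1C(O)OC3=O)(C(C)C)C(C)C
F0 | step 18 | none | none
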